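The oxolane atoms C3 and C4, the exocyclic CH2 on C4 and C1 of the 3,4-dimethoxyphenyl ring form one unbroken chain, and the C3 CH2OH is cis to the C4 arylmethyl group. A radical formed at C3 can therefore make C3–C4, move to that CH2 and take up the arene there.
Disconnection 1 (key step, closes the oxolane, the only ring that is built): C3–C4 and CH2–aryl are cut together. This gives the N-hydroxyphthalimide ester of a (3S)-3-allyloxy-3-aryl-2-(silyloxymethyl)propanoic acid and 4-iodoveratrole.
Disconnection 2: the O–allyl bond (allyl trichloroacetimidate) and the oxolane C2–C3 bond (Evans syn aldol of a 3-silyloxypropanoyl imide with O-benzylvanillin). Only C2 must be set here, because the carboxyl-bearing carbon becomes planar in the key step.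
End game: fluoride desilylation, then hydrogenolysis of the phenolic benzyl ether. Both benzene rings are bought.
Key step: step 8

Remark on the chemistry: ring atoms are numbered O1, C2 (aryl), C3 (CH2OH), C4 (arylmethyl), C5. In the open-chain propanoic acid derivatives the carbinol carbon C3 becomes oxolane C2 and the carboxyl-bearing C2 becomes oxolane C3. The configuration at the carboxyl-bearing carbon is assumed not to influence the key step, since decarboxylation gives a planar radical.

Step 1
Reactants: 1 methyl 3-hydroxypropanoate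
Product: 2 methyl 3-(tert-butyldimethylsilyloxy)propanoate
Conditions: TBSCl, imidazole, CH2Cl2, 0 °C to rt
Reagents that add atoms: tert-butyldimethylsilyl chloride (TBSCl), CC(C)(C)[Si](C)(C)Cl
Why: Imidazole-promoted silyl ether formation protects the only hydroxyl group, the later C3 hydroxymethyl oxygen, and no stereocentre is involved.

Step 2
Reactants: 2 methyl 3-(tert-butyldimethylsilyloxy)propanoate
Product: 3 3-(tert-butyldimethylsilyloxy)propanoic acid
Conditions: LiOH·H2O, THF/H2O, 0 °C to rt; then 1 M HCl to pH 4, 0 °C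
Reagents that add atoms: water, O
Why: Saponification of an unhindered methyl ester at 0 °C is faster than E1cB loss of the poor silanolate leaving group, and the primary TBS ether tolerates dilute LiOH and a short work-up at pH 4.

Step 3
Reactants: 3 3-(tert-butyldimethylsilyloxy)propanoic acid; 4 (S)-4-benzyl-1,3-oxazolidin-2-one
Product: 6 (S)-4-benzyl-3-[3-(tert-butyldimethylsilyloxy)propanoyl]-1,3-oxazolidin-2-one, via mixed pivalic anhydride 5 (not isolated)
Conditions: PivCl, Et3N, THF, −20 °C; then LiCl, 4, −20 °C to rt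
Reagents that add atoms: pivaloyl chloride, CC(C)(C)C(=O)Cl (its atoms stay only in 5)
Why: N-Acylation of the oxazolidinone through a mixed pivalic anhydride with LiCl and Et3N needs no strong base, the nitrogen attacks the less hindered carbonyl group of 5, and the auxiliary stereocentre is not touched.

Step 4
Reactants: 6 (S)-4-benzyl-3-[3-(tert-butyldimethylsilyloxy)propanoyl]-1,3-oxazolidin-2-one; 7 4-benzyloxy-3-methoxybenzaldehyde (O-benzylvanillin)
Product: 10 (S)-4-benzyl-3-[(2S,3S)-3-(4-benzyloxy-3-methoxyphenyl)-2-(tert-butyldimethylsilyloxymethyl)-3-hydroxypropanoyl]-1,3-oxazolidin-2-one, via Z-boron enolate 8 (not isolated), via boron aldolate 9 (not isolated)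
Conditions: Bu2BOTf, Et3N, CH2Cl2, −78 to 0 °C; 7, −78 to 0 °C; then pH 7 buffer, MeOH, 30% H2O2, 0 °C
Reagents that add atoms: dibutylboron triflate, CCCCB(CCCC)OS(=O)(=O)C(F)(F)F (its atoms stay only in 8 and 9)
Why: Evans syn aldol reaction: soft enolisation gives the Z-boron enolate 8, which adds to 7 through a Zimmerman–Traxler chair on the enolate face away from the benzyl group of the dipole-aligned auxiliary, so the (2S,3S) syn adduct forms and its carbinol carbon, the later oxolane C2, is set as S.

Step 5
Reactants: 10 (S)-4-benzyl-3-[(2S,3S)-3-(4-benzyloxy-3-methoxyphenyl)-2-(tert-butyldimethylsilyloxymethyl)-3-hydroxypropanoyl]-1,3-oxazolidin-2-one; 11 allyl 2,2,2-trichloroacetimidate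
Product: 12 (S)-4-benzyl-3-[(2S,3S)-3-allyloxy-3-(4-benzyloxy-3-methoxyphenyl)-2-(tert-butyldimethylsilyloxymethyl)propanoyl]-1,3-oxazolidin-2-one
Conditions: 11 (2 equiv), TfOH (5 mol %), cyclohexane/CH2Cl2 2:1, 0 °C
Reagents that add atoms: none
Why: Acid-catalysed O-alkylation with a trichloroacetimidate puts the allyl group on the carbinol oxygen without breaking the C–O bond of the stereocentre and without a base that would start a retro-aldol reaction, while the basic imidate buffers the acid and the cold non-polar medium holds back ionisation of the electron-rich benzylic position; any epimer at that carbon would be a diastereomer and is removed here by chromatography.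

Step 6
Reactants: 12 (S)-4-benzyl-3-[(2S,3S)-3-allyloxy-3-(4-benzyloxy-3-methoxyphenyl)-2-(tert-butyldimethylsilyloxymethyl)propanoyl]-1,3-oxazolidin-2-one
Product: 14 (2S,3S)-3-allyloxy-3-(4-benzyloxy-3-methoxyphenyl)-2-(tert-butyldimethylsilyloxymethyl)propanoic acid, via peroxy acid 13 (not isolated)
Conditions: LiOH, 30% H2O2, THF/H2O 3:1, 0 °C; then aq Na2SO3; 1 M HCl to pH 4, 0 °C
Reagents that add atoms: hydrogen peroxide, OO
Why: Hydroperoxide cleavage of the N-acyl oxazolidinone (LiOOH method) attacks the exocyclic carbonyl group selectively even in hindered imides, sulfite reduces the peroxy acid 13, the auxiliary 4 is recovered, and the weakly basic medium at 0 °C leaves the β-allyloxy group, the alkene and the silyl ether in place.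

Step 7
Reactants: 14 (2S,3S)-3-allyloxy-3-(4-benzyloxy-3-methoxyphenyl)-2-(tert-butyldimethylsilyloxymethyl)propanoic acid
Product: 16 1,3-dioxoisoindolin-2-yl (2S,3S)-3-allyloxy-3-(4-benzyloxy-3-methoxyphenyl)-2-(tert-butyldimethylsilyloxymethyl)propanoate, via O-acylisourea 15 (not isolated)
Conditions: N-hydroxyphthalimide, DIC, DMAP (10 mol %), CH2Cl2, 0 °C to rt
Reagents that add atoms: N-hydroxyphthalimide, O=C1c2ccccc2C(=O)N1O; N,N'-diisopropylcarbodiimide (DIC), CC(C)N=C=NC(C)C (its atoms stay only in 15)
Why: Steglich-type carbodiimide esterification with N-hydroxyphthalimide gives the redox-active ester under nearly neutral conditions, and epimerisation at the α-carbon would not matter because this centre is erased in step 8.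

Step 8
Reactants: 16 1,3-dioxoisoindolin-2-yl (2S,3S)-3-allyloxy-3-(4-benzyloxy-3-methoxyphenyl)-2-(tert-butyldimethylsilyloxymethyl)propanoate; 17 4-iodo-1,2-dimethoxybenzene (4-iodoveratrole)
Product: 20 tert-butyl{[(2S,3R,4R)-2-(4-benzyloxy-3-methoxyphenyl)-4-(3,4-dimethoxybenzyl)oxolan-3-yl]methoxy}dimethylsilane, via C3 radical 18 (not isolated), via cyclised primary radical 19 (not isolated)
Conditions: 17 (2 equiv), NiBr2(dme) (10 mol %), 4,4'-di-tert-butyl-2,2'-bipyridine (dtbbpy, 12 mol %), nBu4NPF6 (0.1 M), DMA (about 0.02 M), undivided cell, Zn anode, reticulated vitreous carbon cathode, constant current (about 2.5 F/mol), rt, slow addition of 16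
Reagents that add atoms: none
Why: Proposed new method: low-valent (dtbbpy)Ni made at the cathode passes one electron to the phthalimide unit of 16, and the radical anion loses phthalimidate and CO2 to give the secondary C3 radical 18, while zerovalent nickel inserts into the C–I bond of 17 to give (dtbbpy)Ni(Ar)I. Radical 18 closes the oxolane ring 5-exo-trig onto the inner alkene carbon of the O-allyl group (C3–C4 bond), and the primary radical 19 adds to (dtbbpy)Ni(Ar)I to give a trivalent nickel species whose reductive elimination forms the CH2–aryl bond. The closest known reaction types are the nickel-catalysed electroreductive decarboxylative arylation of N-hydroxyphthalimide esters with aryl iodides and the nickel-catalysed reductive cyclisation and arylation of β-haloalkyl allyl ethers, so only the union of this radical source with this relay is new. C3 is controlled by the fixed C2 centre, because in the chair-like Beckwith–Houk transition state the C2 aryl group lies pseudo-equatorial and the CH2OTBS group on the planar radical carbon turns away from it (2,3-trans). C4 is controlled by the same transition state, in which the preference of a 2-substituted 5-hexenyl radical (2,4-trans in ring numbering) and that of a 1-substituted one (1,5-cis, here 3,4-cis) select the same alkene face. The step needs ring closure to be faster than capture of 18 by nickel, which would end in direct C3 arylation or β-alkoxide loss, and this is secured by the ether oxygen in the tether, which speeds up closure relative to an all-carbon chain, by the two branched neighbours of the radical carbon, which slow its capture, and by a low nickel concentration through dilution and slow addition of 16.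

Step 9
Reactants: 20 tert-butyl{[(2S,3R,4R)-2-(4-benzyloxy-3-methoxyphenyl)-4-(3,4-dimethoxybenzyl)oxolan-3-yl]methoxy}dimethylsilane
Product: 21 [(2S,3R,4R)-2-(4-benzyloxy-3-methoxyphenyl)-4-(3,4-dimethoxybenzyl)oxolan-3-yl]methanol
Conditions: TBAF, THF, 0 °C to rt; water work-up
Reagents that add atoms: none
Why: Fluoride-induced cleavage of the silyl ether, driven by the strong Si–F bond, frees the primary alcohol and touches neither the benzyl ether nor the three ring stereocentres.

Step 10
Reactants: 21 [(2S,3R,4R)-2-(4-benzyloxy-3-methoxyphenyl)-4-(3,4-dimethoxybenzyl)oxolan-3-yl]methanol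
Product: 22 4'-O-methyllariciresinol, 4-[(2S,3R,4R)-4-(3,4-dimethoxybenzyl)-3-(hydroxymethyl)oxolan-2-yl]-2-methoxyphenol
Conditions: H2 (1 atm), 10% Pd/C, EtOAc, rt, stopped as soon as 21 is consumed
Reagents that add atoms: none
Why: Catalytic hydrogenolysis cleaves the phenolic benzyl ether clearly faster than the cyclic benzylic C2–O1 bond, so a short reaction at 1 atm in EtOAc should leave the oxolane and its stereocentres intact.

Compound list
1 | methyl 3-hydroxypropanoate | COC(=O)CCO | starting material
2 | methyl 3-(tert-butyldimethylsilyloxy)propanoate | COC(=O)CCO[Si](C)(C)C(C)(C)C | intermediate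
3 | 3-(tert-butyldimethylsilyloxy)propanoic acid | OC(=O)CCO[Si](C)(C)C(C)(C)C | intermediate
4 | (S)-4-benzyl-1,3-oxazolidin-2-one | O=C1N[C@@H](Cc2ccccc2)CO1 | starting material
5 | 3-(tert-butyldimethylsilyloxy)propanoic pivalic anhydride (not isolated) | CC(C)(C)C(=O)OC(=O)CCO[Si](C)(C)C(C)(C)C | intermediate
6 | (S)-4-benzyl-3-[3-(tert-butyldimethylsilyloxy)propanoyl]-1,3-oxazolidin-2-one | O=C(CCO[Si](C)(C)C(C)(C)C)N1[C@@H](Cc2ccccc2)COC1=O | intermediate
7 | 4-benzyloxy-3-methoxybenzaldehyde | COc1cc(C=O)ccc1OCc1ccccc1 | starting material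
8 | (Z)-dibutylboron enolate of 6 (not isolated) | CCCCB(CCCC)O/C(=C\CO[Si](C)(C)C(C)(C)C)N1[C@@H](Cc2ccccc2)COC1=O | intermediate
9 | dibutylboron aldolate, O-boryl form of 10 (not isolated) | COc1cc([C@@H](OB(CCCC)CCCC)[C@H](CO[Si](C)(C)C(C)(C)C)C(=O)N2[C@@H](Cc3ccccc3)COC2=O)ccc1OCc1ccccc1 | intermediate
10 | (S)-4-benzyl-3-[(2S,3S)-3-(4-benzyloxy-3-methoxyphenyl)-2-(tert-butyldimethylsilyloxymethyl)-3-hydroxypropanoyl]-1,3-oxazolidin-2-one | COc1cc([C@@H](O)[C@H](CO[Si](C)(C)C(C)(C)C)C(=O)N2[C@@H](Cc3ccccc3)COC2=O)ccc1OCc1ccccc1 | intermediate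
11 | allyl 2,2,2-trichloroacetimidate | C=CCOC(=N)C(Cl)(Cl)Cl | starting material
12 | (S)-4-benzyl-3-[(2S,3S)-3-allyloxy-3-(4-benzyloxy-3-methoxyphenyl)-2-(tert-butyldimethylsilyloxymethyl)propanoyl]-1,3-oxazolidin-2-one | COc1cc([C@@H](OCC=C)[C@H](CO[Si](C)(C)C(C)(C)C)C(=O)N2[C@@H](Cc3ccccc3)COC2=O)ccc1OCc1ccccc1 | intermediate
13 | (2S,3S)-3-allyloxy-3-(4-benzyloxy-3-methoxyphenyl)-2-(tert-butyldimethylsilyloxymethyl)propaneperoxoic acid (not isolated) | COc1cc([C@@H](OCC=C)[C@H](CO[Si](C)(C)C(C)(C)C)C(=O)OO)ccc1OCc1ccccc1 | intermediate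
14 | (2S,3S)-3-allyloxy-3-(4-benzyloxy-3-methoxyphenyl)-2-(tert-butyldimethylsilyloxymethyl)propanoic acid | COc1cc([C@@H](OCC=C)[C@H](CO[Si](C)(C)C(C)(C)C)C(=O)O)ccc1OCc1ccccc1 | intermediate
15 | O-acyl-N,N'-diisopropylisourea of 14 (not isolated) | COc1cc([C@@H](OCC=C)[C@H](CO[Si](C)(C)C(C)(C)C)C(=O)OC(=NC(C)C)NC(C)C)ccc1OCc1ccccc1 | intermediate
16 | 1,3-dioxoisoindolin-2-yl (2S,3S)-3-allyloxy-3-(4-benzyloxy-3-methoxyphenyl)-2-(tert-butyldimethylsilyloxymethyl)propanoate | COc1cc([C@@H](OCC=C)[C@H](CO[Si](C)(C)C(C)(C)C)C(=O)ON2C(=O)c3ccccc3C2=O)ccc1OCc1ccccc1 | intermediate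
17 | 4-iodo-1,2-dimethoxybenzene | COc1ccc(I)cc1OC | starting material
18 | (1S)-1-allyloxy-1-(4-benzyloxy-3-methoxyphenyl)-3-(tert-butyldimethylsilyloxy)propan-2-yl radical (not isolated) | COc1cc([C@@H](OCC=C)[CH]CO[Si](C)(C)C(C)(C)C)ccc1OCc1ccccc1 | intermediate
19 | [(2S,3R,4R)-2-(4-benzyloxy-3-methoxyphenyl)-3-(tert-butyldimethylsilyloxymethyl)oxolan-4-yl]methyl radical (not isolated) | COc1cc([C@H]2OC[C@H]([CH2])[C@@H]2CO[Si](C)(C)C(C)(C)C)ccc1OCc1ccccc1 | intermediate
20 | tert-butyl{[(2S,3R,4R)-2-(4-benzyloxy-3-methoxyphenyl)-4-(3,4-dimethoxybenzyl)oxolan-3-yl]methoxy}dimethylsilane | COc1cc([C@H]2OC[C@H](Cc3ccc(OC)c(OC)c3)[C@@H]2CO[Si](C)(C)C(C)(C)C)ccc1OCc1ccccc1 | intermediate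
21 | [(2S,3R,4R)-2-(4-benzyloxy-3-methoxyphenyl)-4-(3,4-dimethoxybenzyl)oxolan-3-yl]methanol | COc1cc([C@H]2OC[C@H](Cc3ccc(OC)c(OC)c3)[C@@H]2CO)ccc1OCc1ccccc1 | intermediate
22 | 4'-O-methyllariciresinol | COc1cc([C@H]2OC[C@H](Cc3ccc(OC)c(OC)c3)[C@@H]2CO)ccc1O | target

Total step count: 10. Longest linear sequence: 10 steps (1 to 22). Compounds 4, 7, 11 and 17 enter as bought.

Steps most likely to fail

1. Step 8 (bears the label "Proposed new method:"). Several processes may interfere:
- Nickel may capture the C3 radical before ring closure, ending in direct arylation or β-alkoxide elimination.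
- The primary radical may abstract hydrogen from the solvent.
- The aryl iodide may undergo reductive homocoupling.
- The accumulating phthalimidate may cause base-induced β-elimination of the activated ester.
- Facial selectivity in the closure may be weak.

The fallback uses known chemistry, sets out from 12 and returns at 20. It brings the arene in before the radical step and ends the relay by hydrogen transfer instead of nickel capture. Cross-metathesis of 12 with 3,4-dimethoxystyrene (second-generation Grubbs catalyst, CH2Cl2, reflux) should give the (E)-3-(3,4-dimethoxyphenyl)allyl ether imide F1. LiOH/H2O2 cleavage then gives the corresponding acid F2, and DIC with N-hydroxyphthalimide gives its redox-active ester F3. Visible-light reductive decarboxylation (Ru(bpy)3Cl2 cat., Hantzsch ester, iPr2NEt, CH2Cl2, blue LED) is an intramolecular Giese-type radical addition. It releases the same C3 radical, which closes 5-exo-trig onto the styrene-type double bond through the same chair-like transition state. The resulting benzylic radical takes hydrogen from the Hantzsch ester to give 20.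

2. Step 5. Acid may ionise the electron-rich benzylic C–O bond, with loss of configuration at the only stereocentre that is carried forward. The silyl ether may be partly lost, or the arene may undergo Friedel–Crafts allylation. The fallback sets out from 10 and returns at 14, and it replaces acid catalysis by a Williamson etherification on a substrate that cannot undergo retro-aldol cleavage. LiOH/H2O2 cleavage of 10 gives the free (2S,3S)-β-hydroxy acid F4. Its disodium salt (NaH, 2.2 equiv, THF/DMF, 0 °C) is inert to retro-aldol cleavage, because the fragment expelled would be a carboxylate dianion. The more nucleophilic alkoxide is then allylated with allyl bromide (1.1 equiv), and acidification to pH 4 gives 14. The mixture is kept cold to hold back a 1,3-shift of the silyl group.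

3. Step 4. Silanolate may be lost by β-elimination from the boron-activated imide or its enolate during enolisation, or the addition to the electron-rich aldehyde may be sluggish. The fallback sets out from 4 and 7 and returns at 10, and it carries the hydroxymethyl carbon as a vinyl group that cannot leave. Acylation of 4 (n-BuLi, (E)-crotonyl chloride, THF, −78 °C) gives the N-crotonyl imide F5. Bu2BOTf and Et3N form the boron dienolate by γ-deprotonation. This reacts at its α-carbon with 7 in the same Evans syn sense to give the α-vinyl aldol F6. Ozonolysis (CH2Cl2/MeOH, −78 °C) with NaBH4 work-up gives the diol F7. Selective silylation of its primary hydroxyl group (TBSCl, imidazole, CH2Cl2, 0 °C) gives 10.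

Further compounds
F1 | step 8 | (S)-4-benzyl-3-[(2S,3S)-3-(4-benzyloxy-3-methoxyphenyl)-2-(tert-butyldimethylsilyloxymethyl)-3-[(E)-3-(3,4-dimethoxyphenyl)allyloxy]propanoyl]-1,3-oxazolidin-2-one | COc1cc([C@@H](OC/C=C/c4ccc(OC)c(OC)c4)[C@H](CO[Si](C)(C)C(C)(C)C)C(=O)N2[C@@H](Cc3ccccc3)COC2=O)ccc1OCc1ccccc1
F2 | step 8 | (2S,3S)-3-(4-benzyloxy-3-methoxyphenyl)-2-(tert-butyldimethylsilyloxymethyl)-3-[(E)-3-(3,4-dimethoxyphenyl)allyloxy]propanoic acid | COc1cc([C@@H](OC/C=C/c4ccc(OC)c(OC)c4)[C@H](CO[Si](C)(C)C(C)(C)C)C(=O)O)ccc1OCc1ccccc1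
F3 | step 8 | 1,3-dioxoisoindolin-2-yl ester of F2 | COc1cc([C@@H](OC/C=C/c4ccc(OC)c(OC)c4)[C@H](CO[Si](C)(C)C(C)(C)C)C(=O)ON2C(=O)c3ccccc3C2=O)ccc1OCc1ccccc1
F4 | step 5 | (2S,3S)-3-(4-benzyloxy-3-methoxyphenyl)-2-(tert-butyldimethylsilyloxymethyl)-3-hydroxypropanoic acid | COc1cc([C@@H](O)[C@H](CO[Si](C)(C)C(C)(C)C)C(=O)O)ccc1OCc1ccccc1
F5 | step 4 | (S)-4-benzyl-3-[(E)-but-2-enoyl]-1,3-oxazolidin-2-one | C/C=C/C(=O)N1[C@@H](Cc2ccccc2)COC1=O
F6 | step 4 | (S)-4-benzyl-3-[(2S)-2-[(S)-(4-benzyloxy-3-methoxyphenyl)(hydroxy)methyl]but-3-enoyl]-1,3-oxazolidin-2-one | COc1cc([C@@H](O)[C@H](C=C)C(=O)N2[C@@H](Cc3ccccc3)COC2=O)ccc1OCc1ccccc1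
F7 | step 4 | (S)-4-benzyl-3-[(2S,3S)-3-(4-benzyloxy-3-methoxyphenyl)-3-hydroxy-2-(hydroxymethyl)propanoyl]-1,3-oxazolidin-2-one | COc1cc([C@@H](O)[C@H](CO)C(=O)N2[C@@H](Cc3ccccc3)COC2=O)ccc1OCc1ccccc1
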